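**Retrosynthetic overview**
1. The γ-butyrolactone is made last, by ring-expansion carbonylation (four- to five-membered) of a 3-substituted oxetane; this also sets the lactone stereocentre.
2. The decalin–side-chain bond comes from a B-alkyl Suzuki coupling of a tetrasubstituted decalin enol triflate with the hydroborated vinyl end of a (Z)-dienyl diol.
3. The dienyl diol is assembled in one pot from vinylmagnesium bromide, propargyl alcohol (anti-carbomagnesiation fixes the Z-alkene) and an (S)-oxetanyl epoxide (from oxetane-3-carbaldehyde, kinetic resolution).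
4. The decalin comes from a Robinson annulation on 2-methylcyclopentane-1,3-dione (ring A and the quaternary centre), then diazoethane ring expansion of the cyclopentanone (five- to six-membered) to ring B with its methyl group, then reductive methylation and deoxygenation of ring A.
5. Ring order: ring A, then ring B by expansion, then the lactone by expansion of the purchased oxetane ring.

Assumption: diazoethane is used as a freshly distilled ether solution (from commercial N-ethyl-N-nitrosourea and KOH) and counted as a reagent; the methyl-bearing carbon next to the ring B carbonyl in 5–10 is carried as an epimer mixture because it becomes sp2 in 12.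

**Step 1**
Reactants: 1 2-methylcyclopentane-1,3-dione; 2 pent-1-en-3-one (ethyl vinyl ketone)
Product: 4 (S)-4,7a-dimethyl-2,3,7,7a-tetrahydro-1H-indene-1,5(6H)-dione, via triketone 3 (not isolated)
Conditions: 2 (1.5 equiv), Et3N (5 mol%), EtOAc, 25 °C; evaporate; L-phenylalanine (1.0 equiv), HClO4 (1 M aq, 0.4 equiv), MeCN, 80 °C; recrystallise
Reagents that add atoms: none
Why: Michael addition followed by amino-acid-catalysed intramolecular aldol condensation (Hajos–Parrish-type Robinson annulation), in which the L-phenylalanine enamine distinguishes the two enantiotopic ring carbonyls of 3 and so fixes the quaternary methyl-bearing centre as S.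

**Step 2**
Reactants: 4 (S)-4,7a-dimethyl-2,3,7,7a-tetrahydro-1H-indene-1,5(6H)-dione
Product: 5 (8aS)-2,5,8a-trimethyl-3,4,8,8a-tetrahydronaphthalene-1,6(2H,7H)-dione (mixture of 2-epimers)
Conditions: CH3CHN2 (1.5 equiv, Et2O), Sc(OTf)3 (10 mol%), CH2Cl2, −78 → −40 °C
Reagents that add atoms: diazoethane, CC=[N+]=[N-]
Why: Lewis-acid-catalysed diazoalkane ring expansion (Tiffeneau–Demjanov-type 1,2-shift), in which diazoethane adds to the strained saturated cyclopentanone carbonyl rather than the conjugated one and the less substituted CH2 migrates with loss of N2 (as in D-homoannulation of 17-oxo steroids), inserting CH(CH3) between C=O and CH2; the new centre is an inconsequential epimer mixture.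

**Step 3**
Reactants: 5 (8aS)-2,5,8a-trimethyl-3,4,8,8a-tetrahydronaphthalene-1,6(2H,7H)-dione
Product: 7 (4aS,8aR)-5-hydroxy-1,1,4a,6-tetramethyloctahydronaphthalen-2(1H)-one (epimers at C5/C6), via dilithium enolate 6 (not isolated)
Conditions: Li (5 equiv), t-BuOH (2.0 equiv), NH3/THF, −78 → −33 °C; isoprene; MeI (6 equiv), −78 → 20 °C; aq NH4Cl
Reagents that add atoms: iodomethane, CI
Why: Stork reductive alkylation (dissolving-metal enone reduction, then enolate C-methylation), in which axial protonation of the β-carbon anti to the angular methyl sets the trans ring fusion, the regiospecific enolate gives the gem-dimethyl ketone, and the hindered ring B ketone is reduced to its alkoxide, which masks it for step 4.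

**Step 4**
Reactants: 7 (4aS,8aR)-5-hydroxy-1,1,4a,6-tetramethyloctahydronaphthalen-2(1H)-one
Product: 9 (4aS,8aS)-2,5,5,8a-tetramethyldecahydronaphthalen-1-ol (epimers at C1/C2), via hydrazone 8 (not isolated)
Conditions: N2H4·H2O (10 equiv), KOH (6 equiv), diethylene glycol, 130 °C then 210 °C
Reagents that add atoms: none
Why: Wolff–Kishner reduction (Huang–Minlon procedure), in which the hydrazone of the ring A ketone loses N2 under base to give CH2 while the secondary alcohol and the ring-fusion stereocentres are untouched.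

**Step 5**
Reactants: 9 (4aS,8aS)-2,5,5,8a-tetramethyldecahydronaphthalen-1-ol
Product: 10 (4aS,8aS)-2,5,5,8a-tetramethyloctahydronaphthalen-1(2H)-one (2-epimers)
Conditions: Pr4N[RuO4] (5 mol%), N-methylmorpholine N-oxide (1.5 equiv), 4 Å MS, CH2Cl2, 20 °C
Reagents that add atoms: none
Why: Ley–Griffith oxidation of the hindered secondary alcohol, which converges the carbinol epimers to one ketone without touching the ring-fusion centres.

**Step 6**
Reactants: 10 (4aS,8aS)-2,5,5,8a-tetramethyloctahydronaphthalen-1(2H)-one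
Product: 12 (4aS,8aS)-2,5,5,8a-tetramethyl-3,4,4a,5,6,7,8,8a-octahydronaphthalen-1-yl trifluoromethanesulfonate, via potassium enolate 11 (not isolated)
Conditions: KHMDS (1.3 equiv), THF, −78 → 0 °C; PhNTf2 (1.3 equiv), −78 → 20 °C
Reagents that add atoms: N-phenylbis(trifluoromethanesulfonimide), O=S(=O)(N(c1ccccc1)S(=O)(=O)C(F)(F)F)C(F)(F)F
Why: Enolate O-triflation, regiospecific because the ketone can enolise only towards the methyl-bearing carbon (the other α-carbon is quaternary), so the tetrasubstituted enol triflate is the only one possible and the epimeric centre is erased.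

**Step 7**
Reactants: 13 oxetane-3-carbaldehyde
Product: 14 rac-3-(oxiran-2-yl)oxetane
Conditions: Me3S+ I− (1.2 equiv), NaH (1.2 equiv), DMSO/THF, 0 °C; then 13, 0 → 20 °C
Reagents that add atoms: trimethylsulfonium iodide, C[S+](C)C.[I-]
Why: Corey–Chaykovsky epoxidation, in which the sulfonium ylide adds to the aldehyde and the betaine closes to the terminal epoxide (racemic at the new centre); enolisation of the aldehyde is disfavoured because it would put a double bond exocyclic to the four-membered ring.

**Step 8**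
Reactants: 14 rac-3-(oxiran-2-yl)oxetane
Product: 15 (S)-3-(oxiran-2-yl)oxetane
Conditions: (S,S)-(salen)Co(OAc) (0.5 mol%, trivalent cobalt; salen = N,N′-bis(3,5-di-tert-butylsalicylidene)cyclohexane-1,2-diaminate), H2O (0.55 equiv), THF, 0 → 20 °C; distil
Reagents that add atoms: none
Why: Jacobsen hydrolytic kinetic resolution, in which the (S,S)-catalyst hydrates the (R)-epoxide selectively and leaves the (S)-epoxide (the future carbinol centre) in high ee at just under half the mass.

**Step 9**
Reactants: 15 (S)-3-(oxiran-2-yl)oxetane; 16 vinylmagnesium bromide; 17 prop-2-yn-1-ol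
Product: 19 (1R,3Z)-4-(hydroxymethyl)-1-(oxetan-3-yl)hexa-3,5-dien-1-ol, via alkenylmagnesium 18 (not isolated)
Conditions: 17 (1.3 equiv), 16 (2.7 equiv), CuI (15 mol%), THF, 0 → 25 °C; then 15 (1.0 equiv), −30 → 0 °C; aq NH4Cl
Reagents that add atoms: none
Why: Copper-catalysed anti-carbomagnesiation of the propargylic alkoxide followed by copper-catalysed SN2 opening of the terminal epoxide, in which vinyl adds to the internal alkyne carbon anti to magnesium (held cis to CH2O–Mg in a five-membered chelate) so that C–C bond formation with retention gives the (Z)-alkene, and attack at the epoxide CH2 leaves the carbinol centre untouched (now labelled 1R).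

**Step 10**
Reactants: 12 (4aS,8aS)-2,5,5,8a-tetramethyl-3,4,4a,5,6,7,8,8a-octahydronaphthalen-1-yl trifluoromethanesulfonate; 19 (1R,3Z)-4-(hydroxymethyl)-1-(oxetan-3-yl)hexa-3,5-dien-1-ol
Product: 21 (1R,3Z)-4-(hydroxymethyl)-1-(oxetan-3-yl)-6-[(4aS,8aS)-2,5,5,8a-tetramethyl-3,4,4a,5,6,7,8,8a-octahydronaphthalen-1-yl]hex-3-en-1-ol, via alkylborane 20 (not isolated)
Conditions: 19 (1.2 equiv), 9-BBN (3.8 equiv), THF, 0 → 25 °C; then 12 (1.0 equiv), Pd(dppf)Cl2 (5 mol%), K3PO4 (3 M aq, 3 equiv), DMF, 60 °C
Reagents that add atoms: none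
Why: Anti-Markovnikov hydroboration of the terminal vinyl group (the trisubstituted alkene is too hindered for 9-BBN; the two hydroxyls are borylated and freed again on work-up) followed by B-alkyl Suzuki–Miyaura coupling with the enol triflate, which touches no stereocentre or alkene geometry.

**Step 11**
Reactants: 21 (1R,3Z)-4-(hydroxymethyl)-1-(oxetan-3-yl)-6-[(4aS,8aS)-2,5,5,8a-tetramethyl-3,4,4a,5,6,7,8,8a-octahydronaphthalen-1-yl]hex-3-en-1-ol
Product: 22 (4R)-4-[(1R,3Z)-1-hydroxy-4-(hydroxymethyl)-6-[(4aS,8aS)-2,5,5,8a-tetramethyl-3,4,4a,5,6,7,8,8a-octahydronaphthalen-1-yl]hex-3-en-1-yl]oxolan-2-one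
Conditions: CO (40 bar), [(R,R)-(salen)Cr(THF)2][Co(CO)4] (5 mol%, trivalent chromium cation, same salen ligand as in step 8; antipode chosen by screening), 1,2-dimethoxyethane, 60 °C
Reagents that add atoms: carbon monoxide, [C-]#[O+]
Why: Proposed new method: desymmetrising ring-expansion carbonylation of a 3-substituted oxetane by a chiral Lewis-acid/cobaltate ion pair, in which the chromium cation binds the oxetane oxygen (helped by the neighbouring hydroxyl), [Co(CO)4]− opens one of the two diastereotopic CH2–O bonds by SN2 attack inside the chiral pocket, CO inserts into the C–Co bond by 1,2-alkyl migration and the metal alkoxide closes the five-membered lactone, so the choice of CH2 sets the lactone centre as R; the closest known reactions are the achiral Lewis-acid/[Co(CO)4]− carbonylation of oxetanes to γ-butyrolactones and the enantioselective carbonylative desymmetrisation of meso-epoxides.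

**Compound list**
1 | 2-methylcyclopentane-1,3-dione | CC1C(=O)CCC1=O | starting material
2 | pent-1-en-3-one | CCC(=O)C=C | starting material
3 | 2-methyl-2-(3-oxopentyl)cyclopentane-1,3-dione | CCC(=O)CCC1(C)C(=O)CCC1=O | intermediate (not isolated)
4 | (S)-4,7a-dimethyl-2,3,7,7a-tetrahydro-1H-indene-1,5(6H)-dione | O=C1[C@@]2(C)CCC(=O)C(C)=C2CC1 | intermediate
5 | (8aS)-2,5,8a-trimethyl-3,4,8,8a-tetrahydronaphthalene-1,6(2H,7H)-dione (2-epimers) | CC1C(=O)[C@@]2(C)CCC(=O)C(C)=C2CC1 | intermediate
6 | dilithium enolate/alkoxide from reduction of 5 | [Li+].[Li+].CC1C([O-])[C@@]2(C)CCC([O-])=C(C)[C@@H]2CC1 | intermediate (not isolated)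
7 | (4aS,8aR)-5-hydroxy-1,1,4a,6-tetramethyloctahydronaphthalen-2(1H)-one (epimers at C5/C6) | CC1C(O)[C@@]2(C)CCC(=O)C(C)(C)[C@@H]2CC1 | intermediate
8 | hydrazone of 7 at the ring A carbonyl | CC1C(O)[C@@]2(C)CCC(=NN)C(C)(C)[C@@H]2CC1 | intermediate (not isolated)
9 | (4aS,8aS)-2,5,5,8a-tetramethyldecahydronaphthalen-1-ol (epimers at C1/C2) | CC1C(O)[C@@]2(C)CCCC(C)(C)[C@@H]2CC1 | intermediate
10 | (4aS,8aS)-2,5,5,8a-tetramethyloctahydronaphthalen-1(2H)-one (2-epimers) | CC1C(=O)[C@@]2(C)CCCC(C)(C)[C@@H]2CC1 | intermediate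
11 | potassium enolate of 10 | [K+].CC1=C([O-])[C@@]2(C)CCCC(C)(C)[C@@H]2CC1 | intermediate (not isolated)
12 | (4aS,8aS)-2,5,5,8a-tetramethyl-3,4,4a,5,6,7,8,8a-octahydronaphthalen-1-yl trifluoromethanesulfonate | CC1=C(OS(=O)(=O)C(F)(F)F)[C@@]2(C)CCCC(C)(C)[C@@H]2CC1 | intermediate
13 | oxetane-3-carbaldehyde | O=CC1COC1 | starting material
14 | rac-3-(oxiran-2-yl)oxetane | C1OC1C2COC2 | intermediate
15 | (S)-3-(oxiran-2-yl)oxetane | C1O[C@H]1C2COC2 | intermediate
16 | vinylmagnesium bromide | C=C[Mg]Br | starting material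
17 | prop-2-yn-1-ol | C#CCO | starting material
18 | {(1Z)-2-[(bromomagnesiooxy)methyl]buta-1,3-dien-1-yl}magnesium bromide | Br[Mg]/C=C(/C=C)CO[Mg]Br | intermediate (not isolated)
19 | (1R,3Z)-4-(hydroxymethyl)-1-(oxetan-3-yl)hexa-3,5-dien-1-ol | C=C/C(=C/C[C@@H](O)C1COC1)CO | intermediate
20 | B-alkyl-9-BBN adduct of 19 with both hydroxyls as 9-BBN borinates | B1(C2CCCC1CCC2)CC/C(=C/C[C@@H](OB1C2CCCC1CCC2)C1COC1)COB1C2CCCC1CCC2 | intermediate (not isolated)
21 | (1R,3Z)-4-(hydroxymethyl)-1-(oxetan-3-yl)-6-[(4aS,8aS)-2,5,5,8a-tetramethyl-3,4,4a,5,6,7,8,8a-octahydronaphthalen-1-yl]hex-3-en-1-ol | CC1=C(CC/C(=C/C[C@@H](O)C2COC2)CO)[C@@]2(C)CCCC(C)(C)[C@@H]2CC1 | intermediate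
22 | (4R)-4-[(1R,3Z)-1-hydroxy-4-(hydroxymethyl)-6-[(4aS,8aS)-2,5,5,8a-tetramethyl-3,4,4a,5,6,7,8,8a-octahydronaphthalen-1-yl]hex-3-en-1-yl]oxolan-2-one | CC1=C(CC/C(=C/C[C@@H](O)[C@H]2COC(=O)C2)CO)[C@@]2(C)CCCC(C)(C)[C@@H]2CC1 | target

**Totals**
Total step count: 11. Longest linear sequence: 8 steps (steps 1–6, 10, 11); the side-chain branch is steps 7–9.

**Steps most likely to fail, with fallbacks**

Step 11 (the proposed new carbonylation) may fail on selectivity between the two CH2–O bonds or on tolerance of the free diol. The fallback uses known chemistry and brings the lactone in ready-made. It sets out from alkenylmagnesium 18 and triflate 12. Rhodium-catalysed asymmetric 1,4-addition of potassium vinyltrifluoroborate to furan-2(5H)-one ([Rh(cod)Cl]2 with BINAP, antipode chosen for the S product) gives (S)-4-vinyloxolan-2-one F1. Catalyst-controlled epoxidation of the terminal alkene (Ti(OiPr)4 with a chiral salalen ligand, aqueous H2O2) gives (4R)-4-[(2S)-oxiran-2-yl]oxolan-2-one F2. Alkenylmagnesium 18 is converted into the alkenylcopper with CuBr·SMe2 and opens F2 with BF3·OEt2 at −78 °C (the lactone is inert to the organocopper) to give (4R)-4-[(1R,3Z)-1-hydroxy-4-(hydroxymethyl)hexa-3,5-dien-1-yl]oxolan-2-one F3. Hydroboration of F3 and coupling with 12 as in step 10 returns directly at 22.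

Step 9 (three-component coupling) may fail at the vinyl Grignard carbomagnesiation or at the epoxide opening by the chelated alkenylmagnesium. The fallback builds the alkene from an alkyne instead and sets out from epoxide 15. Opening 15 with the dilithium salt of 17 (n-BuLi, THF/DMPU) gives (5R)-5-(oxetan-3-yl)pent-2-yne-1,5-diol F4. Cp2TiCl2-catalysed syn-hydromagnesiation (i-BuMgCl, Et2O) places magnesium on the alkyne carbon next to the CH2O–Mg group, and Pd(PPh3)4-catalysed coupling of that alkenylmagnesium with vinyl bromide returns to the route at 19 with the same (Z)-geometry.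

Step 3 (one-pot reduction of enone and hindered ketone with enolate methylation) may give mixtures at the ring B carbonyl. The fallback keeps that ketone and removes the ring A oxygen through a dithiolane; it sets out from 5. Using only 2.2 equiv Li with 1.0 equiv t-BuOH in NH3/THF at −78 °C and quenching with MeI reduces the enone alone and gives (4aS,8aS)-1,1,4a,6-tetramethyloctahydronaphthalene-2,5-dione F5. Ethane-1,2-dithiol with BF3·OEt2 ketalises only the less hindered ring A carbonyl to give (4a′S,8a′R)-1′,1′,4a′,6′-tetramethyloctahydro-5′H-spiro[1,3-dithiolane-2,2′-naphthalen]-5′-one F6. Raney Ni in EtOH removes the sulfur and returns to the route at ketone 10, replacing steps 4 and 5.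

**Further compounds**
F1 | step 11 | (S)-4-vinyloxolan-2-one | C=C[C@H]1COC(=O)C1
F2 | step 11 | (4R)-4-[(2S)-oxiran-2-yl]oxolan-2-one | C1O[C@H]1[C@H]2COC(=O)C2
F3 | step 11 | (4R)-4-[(1R,3Z)-1-hydroxy-4-(hydroxymethyl)hexa-3,5-dien-1-yl]oxolan-2-one | C=C/C(=C/C[C@@H](O)[C@H]1COC(=O)C1)CO
F4 | step 9 | (5R)-5-(oxetan-3-yl)pent-2-yne-1,5-diol | OCC#CC[C@@H](O)C1COC1
F5 | step 3 | (4aS,8aS)-1,1,4a,6-tetramethyloctahydronaphthalene-2,5-dione | CC1C(=O)[C@@]2(C)CCC(=O)C(C)(C)[C@@H]2CC1
F6 | step 3 | (4a′S,8a′R)-1′,1′,4a′,6′-tetramethyloctahydro-5′H-spiro[1,3-dithiolane-2,2′-naphthalen]-5′-one | CC1C(=O)[C@@]2(C)CCC3(SCCS3)C(C)(C)[C@@H]2CC1
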